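## Retrosynthetic overview

1. The last bond made is C3–C4 of the acyl chain (C1 = amide carbonyl). A nickel-electrocatalytic decarboxylative alkenylation joins the N-hydroxyphthalimide ester of the complete head-group succinamic acid to (1E,4R)-1-iodo-4-methoxyundec-1-ene. Two acceptor carbons are united and the target is released without protecting groups.
2. The enabling feature is the array O=C1–C2H2–C3H2–C4H=C5H. C3 lies β to the amide carbonyl, so one extra carboxyl on C3 turns C1–C3 into a succinic acid half-amide. C4 is a non-stereogenic sp2 CH of an isolated (E)-alkene and maps onto a stereodefined alkenyl iodide. The reducible 7-oxabicyclo[4.1.0]heptan-2-one (rings A and B) is insulated from C3 by the amide and the chloroalkene.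
3. In the head group, the C2'–CH= bond comes from a Negishi coupling of a ring A alkenylzinc with an (E)-2-chloro-3-iodoallyl succinamate. Anti iodochlorination of propargyl alcohol fixes Cl trans to ring A.
4. Ring A (carbocycle) is bought as 2-methylcyclohex-2-enone; CBS reduction sets C5' and anti hydroboration sets C6'. Ring B (oxirane) is the only ring formed, in step 16, by hydroxyl-directed epoxidation after a Luche reduction has put C1'–OH on the face of CH3 and O-silyl.
5. For the alkenyl iodide, (R)-epichlorohydrin supplies C7, followed by hexyl Grignard, acetylide, O-methylation and hydrozirconation–iodination.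

Key step: step 22

Remark: the SMILES is read as (4E,7R) in the acyl chain, (E) at the chloroalkene (N–CH2 cis and Cl trans to ring A) and (1R,3S,4S,6R) in the bicycle, so oxirane O, OAc and CH3 share one face. Ring A is numbered as a cyclohexanone: C1' C=O, C2' oxirane C with side chain, C3' oxirane CH, C4' CH2, C5' CHOAc, C6' CHCH3.

## Route

### Fragment A: alkenyl iodide (steps 1–4)

Step 1
Reactants: 1 (R)-epichlorohydrin; 2 n-hexylmagnesium bromide
Product: 3 (2R)-1-chlorononan-2-ol
Conditions: CuI (10 mol %), THF, −40 to 0 °C; then H2O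
Reagents that add atoms: none
Why: Copper-catalysed Grignard opening (SN2) at the unsubstituted oxirane carbon does not touch the C–O stereocentre of 1, which becomes C7 of the acyl chain in the (R) series.

Step 2
Reactants: 3 (2R)-1-chlorononan-2-ol
Product: 5 (4R)-undec-1-yn-4-ol, via (R)-1,2-epoxynonane 4 (not isolated)
Conditions: lithium acetylide·ethylenediamine (3 equiv), DMSO, 0 °C to rt; then H2O
Reagents that add atoms: lithium acetylide (ethylenediamine complex), [Li]C#C
Why: One equivalent of acetylide closes the chlorohydrin to the terminal epoxide (intramolecular Williamson reaction) and a second opens it at CH2 (SN2 epoxide alkynylation), so the carbinol centre is never involved and stays (R).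

Step 3
Reactants: 5 (4R)-undec-1-yn-4-ol
Product: 6 (4R)-4-methoxyundec-1-yne
Conditions: NaH, MeI, THF, 0 °C to rt
Reagents that add atoms: methyl iodide, CI
Why: Williamson etherification of the sodium alkoxide installs the C7 methyl ether without affecting the stereocentre, the alkyne C–H being too weakly acidic for NaH under these conditions.

Step 4
Reactants: 6 (4R)-4-methoxyundec-1-yne
Product: 8 (1E,4R)-1-iodo-4-methoxyundec-1-ene, via alkenylzirconocene chloride 7 (not isolated)
Conditions: Cp2Zr(H)Cl (1.3 equiv), THF, rt; then I2, 0 °C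
Reagents that add atoms: Cp2Zr(H)Cl (zirconocene chloride unit only in 7), [H][Zr](Cl)(C1C=CC=C1)C1C=CC=C1; iodine, II
Why: Hydrozirconation adds Zr–H syn with zirconium on the terminal carbon and iodinolysis of the C–Zr bond is retentive, which should give the (E)-alkenyl iodide.

### Fragment B: chloro-iodo-allyl succinamate (steps 5–7)

Step 5
Reactants: 9 prop-2-yn-1-ol
Product: 10 (E)-2-chloro-3-iodoprop-2-en-1-ol
Conditions: ICl (1.05 equiv), CH2Cl2, −78 to 0 °C, dark
Reagents that add atoms: iodine monochloride, ClI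
Why: Electrophilic anti addition of I–Cl through an iodirenium ion that chloride opens at the internal (Markovnikov) carbon should place I and Cl trans, which is the geometry (iodine cis to CH2O) that the chloroalkene of the target needs.

Step 6
Reactants: 10 (E)-2-chloro-3-iodoprop-2-en-1-ol
Product: 12 (E)-2-chloro-3-iodo-N-methylprop-2-en-1-amine, via allylic mesylate 11 (not isolated)
Conditions: MsCl, Et3N, CH2Cl2, −20 °C; then MeNH2 (2 M in THF, 10 equiv), 0 °C to rt
Reagents that add atoms: methanesulfonyl chloride (mesyl group only in 11), CS(=O)(=O)Cl; methylamine, CN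
Why: Mesylation and SN2 displacement at the primary allylic carbon by a large excess of methylamine give the secondary amine, the vinylic halides being inert to SN2 and the alkene geometry unaffected.

Step 7
Reactants: 12 (E)-2-chloro-3-iodo-N-methylprop-2-en-1-amine; 13 4-tert-butoxy-4-oxobutanoic acid
Product: 14 tert-butyl 4-{[(2E)-2-chloro-3-iodoprop-2-en-1-yl](methyl)amino}-4-oxobutanoate
Conditions: EDC·HCl, HOBt, CH2Cl2, 0 °C to rt
Reagents that add atoms: none
Why: Carbodiimide amide coupling joins the secondary amine to the free carboxyl of the succinic half-ester, and the resulting tertiary amide cannot close to a succinimide.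

### Ring A, union and end game (steps 8–22)

Step 8
Reactants: 15 2-methylcyclohex-2-en-1-one
Product: 16 (1S)-2-methylcyclohex-2-en-1-ol
Conditions: (R)-2-methyl-CBS-oxazaborolidine (10 mol %), BH3·SMe2, THF, −20 °C; then H2O
Reagents that add atoms: none
Why: Corey–Bakshi–Shibata reduction, in which the (R)-oxazaborolidine–borane complex binds the ketone with the C(CH3)=CH arm as the large group and delivers hydride to one face, should give the (S)-carbinol that becomes C5'.

Step 9
Reactants: 16 (1S)-2-methylcyclohex-2-en-1-ol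
Product: 17 tert-butyldimethyl{[(1S)-2-methylcyclohex-2-en-1-yl]oxy}silane
Conditions: TBSCl, imidazole, DMF, rt
Reagents that add atoms: tert-butyldimethylsilyl chloride, CC(C)(C)[Si](C)(C)Cl
Why: Imidazole-promoted silylation masks C5'–OH with a group that is a poor leaving group in the later β-silyloxy ketones.

Step 10
Reactants: 17 tert-butyldimethyl{[(1S)-2-methylcyclohex-2-en-1-yl]oxy}silane
Product: 19 (1S,2R,3S)-3-[(tert-butyldimethylsilyl)oxy]-2-methylcyclohexan-1-ol, via alkylborane 18 (not isolated)
Conditions: BH3·THF, THF, 0 °C to rt; then NaOH, H2O2, 0 °C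
Reagents that add atoms: borane (boron only in 18), B; hydrogen peroxide, OO
Why: In this hydroboration–oxidation, allylic 1,2-strain holds the silyloxy group pseudoaxial, so borane adds syn to the opposite face with boron on the CH carbon, which sets C6' (CH3 cis to OTBS) and, after retentive oxidation, a C1' alcohol trans to CH3.

Step 11
Reactants: 19 (1S,2R,3S)-3-[(tert-butyldimethylsilyl)oxy]-2-methylcyclohexan-1-ol
Product: 20 (2S,3S)-3-[(tert-butyldimethylsilyl)oxy]-2-methylcyclohexan-1-one
Conditions: Dess–Martin periodinane, CH2Cl2, 0 °C to rt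
Reagents that add atoms: none
Why: Dess–Martin oxidation under non-basic conditions gives the ketone without epimerising the adjacent C6' centre or eliminating the β-silyloxy group.

Step 12
Reactants: 20 (2S,3S)-3-[(tert-butyldimethylsilyl)oxy]-2-methylcyclohexan-1-one
Product: 22 (5S,6S)-5-[(tert-butyldimethylsilyl)oxy]-6-methylcyclohex-2-en-1-one, via lithium enolate 21 (not isolated)
Conditions: LDA (1.1 equiv), THF, −78 °C; then PhS(Cl)=N-t-Bu, −78 °C
Reagents that add atoms: lithium diisopropylamide (lithium only in 21), [Li]N(C(C)C)C(C)C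
Why: In the Mukaiyama dehydrogenation, kinetic deprotonation at the unhindered C2' methylene, attack of the enolate on sulfur and intramolecular syn elimination at −78 °C give the C2'=C3' enone while C6' is never enolised.

Step 13
Reactants: 22 (5S,6S)-5-[(tert-butyldimethylsilyl)oxy]-6-methylcyclohex-2-en-1-one
Product: 23 (5S,6S)-5-[(tert-butyldimethylsilyl)oxy]-2-iodo-6-methylcyclohex-2-en-1-one
Conditions: I2, pyridine/CH2Cl2 (1:1), 0 °C to rt
Reagents that add atoms: iodine, II
Why: Pyridine-mediated α-iodination of the enone (Baylis–Hillman-type conjugate addition, iodination and elimination) places iodine on C2' under conditions too weakly basic to disturb C5' or C6'.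

Step 14
Reactants: 23 (5S,6S)-5-[(tert-butyldimethylsilyl)oxy]-2-iodo-6-methylcyclohex-2-en-1-one
Product: 24 (1S,5S,6R)-5-[(tert-butyldimethylsilyl)oxy]-2-iodo-6-methylcyclohex-2-en-1-ol
Conditions: NaBH4, CeCl3·7H2O, MeOH, −78 °C
Reagents that add atoms: none
Why: In this Luche 1,2-reduction both half-chair conformers expose the face of C1' opposite to the C6' methyl and C5' silyloxy groups, so hydride should enter there and leave the new hydroxyl cis to both (all-cis array).

Step 15
Reactants: 24 (1S,5S,6R)-5-[(tert-butyldimethylsilyl)oxy]-2-iodo-6-methylcyclohex-2-en-1-ol; 14 tert-butyl 4-{[(2E)-2-chloro-3-iodoprop-2-en-1-yl](methyl)amino}-4-oxobutanoate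
Product: 27 tert-butyl 4-{[(2E)-3-{(4S,5R,6S)-4-[(tert-butyldimethylsilyl)oxy]-6-hydroxy-5-methylcyclohex-1-en-1-yl}-2-chloroprop-2-en-1-yl](methyl)amino}-4-oxobutanoate, via dilithio species 25 (not isolated), via alkenylzinc chloride 26 (not isolated)
Conditions: t-BuLi (3.1 equiv), THF, −78 °C; ZnCl2 (1.5 equiv), −78 to 0 °C; then 14, Pd(PPh3)4 (5 mol %), rt; then H2O
Reagents that add atoms: tert-butyllithium (lithium only in 25 and 26), [Li]C(C)(C)C; zinc chloride (zinc and chlorine only in 26), Cl[Zn]Cl
Why: Iodine–lithium exchange on the lithium alkoxide, transmetalation to zinc and Negishi coupling, in which zerovalent palladium inserts only into the C–I bond of 14 and both alkenyl partners couple with retention, should leave ring A cis to N–CH2 and trans to Cl.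

Step 16
Reactants: 27 diene alcohol
Product: 28 tert-butyl 4-{[(2E)-3-{(1S,2S,3R,4S,6R)-4-[(tert-butyldimethylsilyl)oxy]-2-hydroxy-3-methyl-7-oxabicyclo[4.1.0]heptan-1-yl}-2-chloroprop-2-en-1-yl](methyl)amino}-4-oxobutanoate
Conditions: VO(acac)2 (5 mol %), t-BuOOH (decane), CH2Cl2, 0 °C to rt
Reagents that add atoms: tert-butyl hydroperoxide, CC(C)(C)OO
Why: In this hydroxyl-directed epoxidation the vanadium alkoxide of C1'–OH delivers the peroxide oxygen to C2'=C3' on its own face, which sets both oxirane carbons cis to OH, CH3 and OTBS and closes ring B, while the electron-poor chloroalkene stays intact.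

Step 17
Reactants: 28 epoxy alcohol
Product: 29 tert-butyl 4-{[(2E)-3-{(1R,3S,4S,6R)-4-[(tert-butyldimethylsilyl)oxy]-3-methyl-2-oxo-7-oxabicyclo[4.1.0]heptan-1-yl}-2-chloroprop-2-en-1-yl](methyl)amino}-4-oxobutanoate
Conditions: Dess–Martin periodinane, CH2Cl2, 0 °C to rt
Reagents that add atoms: none
Why: Dess–Martin oxidation of the hindered epoxy alcohol removes the auxiliary C1' stereocentre under neutral conditions that leave the oxirane and C6' unchanged.

Step 18
Reactants: 29 silyloxy epoxy ketone
Product: 30 tert-butyl 4-{[(2E)-2-chloro-3-[(1R,3S,4S,6R)-4-hydroxy-3-methyl-2-oxo-7-oxabicyclo[4.1.0]heptan-1-yl]prop-2-en-1-yl](methyl)amino}-4-oxobutanoate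
Conditions: HF·pyridine, pyridine, THF, 0 °C to rt
Reagents that add atoms: none
Why: Fluoride-driven desilylation in buffered HF·pyridine avoids the retro-aldol and E1cB pathways that a basic fluoride source would open for the β-hydroxy ketone, and it does not cleave the tert-butyl ester.

Step 19
Reactants: 30 hydroxy epoxy ketone
Product: 31 tert-butyl 4-{[(2E)-3-[(1R,3S,4S,6R)-4-acetoxy-3-methyl-2-oxo-7-oxabicyclo[4.1.0]heptan-1-yl]-2-chloroprop-2-en-1-yl](methyl)amino}-4-oxobutanoate
Conditions: Ac2O, pyridine, CH2Cl2, 0 °C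
Reagents that add atoms: acetic anhydride, CC(=O)OC(C)=O
Why: O-Acylation with retention at C5' under weakly basic conditions at 0 °C should keep the β-acetoxy ketone from E1cB elimination.

Step 20
Reactants: 31 acetoxy tert-butyl ester
Product: 32 4-{[(2E)-3-[(1R,3S,4S,6R)-4-acetoxy-3-methyl-2-oxo-7-oxabicyclo[4.1.0]heptan-1-yl]-2-chloroprop-2-en-1-yl](methyl)amino}-4-oxobutanoic acid
Conditions: CF3CO2H/CH2Cl2 (1:4), 0 °C
Reagents that add atoms: none
Why: Acidolysis of the tert-butyl ester (E1 loss of isobutene) frees the carboxyl group, and the oxirane should survive because the adjacent ketone disfavours ionisation at C2'.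

Step 21
Reactants: 32 succinamic acid
Product: 33 1,3-dioxoisoindolin-2-yl 4-{[(2E)-3-[(1R,3S,4S,6R)-4-acetoxy-3-methyl-2-oxo-7-oxabicyclo[4.1.0]heptan-1-yl]-2-chloroprop-2-en-1-yl](methyl)amino}-4-oxobutanoate
Conditions: N-hydroxyphthalimide, DIC, DMAP (5 mol %), CH2Cl2, 0 °C to rt
Reagents that add atoms: N-hydroxyphthalimide, O=C1c2ccccc2C(=O)N1O
Why: Steglich-type esterification converts the carboxyl group into the redox-active ester, the electron-accepting handle that is expelled again in step 22.

Step 22
Reactants: 33 redox-active ester; 8 (1E,4R)-1-iodo-4-methoxyundec-1-ene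
Product: 34 (4E,7R)-N-{(2E)-3-[(1R,3S,4S,6R)-4-acetoxy-3-methyl-2-oxo-7-oxabicyclo[4.1.0]heptan-1-yl]-2-chloroprop-2-en-1-yl}-7-methoxy-N-methyltetradec-4-enamide
Conditions: 33 (1 equiv), 8 (2 equiv), NiCl2·6H2O (20 mol %), 2,2'-bipyridine (20 mol %), AgNO3 (0.3 equiv), Bu4NBF4 (0.1 M), DMF, undivided cell, Mg anode/RVC cathode, constant current, ca. 2.5 F/mol, rt
Reagents that add atoms: none
Why: Cathodic reduction turns the bipyridine complex of divalent nickel into low-valent nickel, which inserts into the C(sp2)–I bond of 8 with retention, while single-electron transfer to the phthalimide unit of 33 releases phthalimide anion and CO2 and leaves the primary radical on C3; capture of this radical by the alkenylnickel species and reductive elimination from trivalent nickel forge C3–C4, the Mg anode supplying the two electrons. The closest known reaction type is the nickel-electrocatalytic decarboxylative alkenylation of N-hydroxyphthalimide esters with alkenyl iodides on a silver-nanoparticle-coated cathode, in which succinic half-ester derivatives serve as two-carbon linchpins, and 33 is the half-amide analogue. It is a cross-electrophile union of two acceptor carbons (C3 next to an activated carboxyl, C4 bearing iodide), so no organometallic reagent ever meets the epoxy ketone, the β-acetoxy ketone or the amide. No ring is closed and no stereocentre is made: the (E)-C4=C5 geometry is carried over from 8 because oxidative addition and reductive elimination at an alkenyl carbon are stereoretentive, and C7 and the four ring stereocentres are spectators at room temperature. The step needs C–I to react before C–Cl, which the weaker C–I bond and the hindered trisubstituted position of chlorine secure, and it needs the ester to be reduced before the epoxy ketone, which the easily reduced phthalimide unit, the low overpotential of the silver-coated cathode and the limited charge secure. Radical capture must also outrun 6-exo or 7-endo addition to the chloroalkene, which should be slow because C(Cl) is fully substituted, the =CH is flanked by the quaternary oxirane carbon and the planar tertiary amide resists the required folding.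

## Compound list

1 | (R)-epichlorohydrin | ClC[C@H]1CO1 | starting material
2 | n-hexylmagnesium bromide | CCCCCC[Mg]Br | starting material
3 | (2R)-1-chlorononan-2-ol | CCCCCCC[C@H](CCl)O | intermediate
4 | (R)-1,2-epoxynonane | CCCCCCC[C@@H]1CO1 | intermediate
5 | (4R)-undec-1-yn-4-ol | CCCCCCC[C@H](CC#C)O | intermediate
6 | (4R)-4-methoxyundec-1-yne | CCCCCCC[C@H](CC#C)OC | intermediate
7 | chlorobis(cyclopentadienyl)[(1E,4R)-4-methoxyundec-1-en-1-yl]zirconium | CCCCCCC[C@H](C/C=C/[Zr](Cl)(C1C=CC=C1)C1C=CC=C1)OC | intermediate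
8 | (1E,4R)-1-iodo-4-methoxyundec-1-ene | CCCCCCC[C@H](C/C=C/I)OC | intermediate
9 | prop-2-yn-1-ol | OCC#C | starting material
10 | (E)-2-chloro-3-iodoprop-2-en-1-ol | OC/C(Cl)=C\I | intermediate
11 | (E)-2-chloro-3-iodoprop-2-en-1-yl methanesulfonate | CS(=O)(=O)OC/C(Cl)=C\I | intermediate
12 | (E)-2-chloro-3-iodo-N-methylprop-2-en-1-amine | CNC/C(Cl)=C\I | intermediate
13 | 4-tert-butoxy-4-oxobutanoic acid (mono-tert-butyl succinate) | CC(C)(C)OC(=O)CCC(=O)O | starting material
14 | tert-butyl 4-{[(2E)-2-chloro-3-iodoprop-2-en-1-yl](methyl)amino}-4-oxobutanoate | CC(C)(C)OC(=O)CCC(=O)N(C)C/C(Cl)=C\I | intermediate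
15 | 2-methylcyclohex-2-en-1-one | CC1=CCCCC1=O | starting material
16 | (1S)-2-methylcyclohex-2-en-1-ol | C1CC[C@H](O)C(C)=C1 | intermediate
17 | tert-butyldimethyl{[(1S)-2-methylcyclohex-2-en-1-yl]oxy}silane | C1CC[C@H](O[Si](C)(C)C(C)(C)C)C(C)=C1 | intermediate
18 | monoalkylborane from 17 (boron on C1', trans to CH3 and to OTBS) | C1CC[C@H](O[Si](C)(C)C(C)(C)C)[C@H](C)[C@H]1B | intermediate
19 | (1S,2R,3S)-3-[(tert-butyldimethylsilyl)oxy]-2-methylcyclohexan-1-ol | C1CC[C@H](O[Si](C)(C)C(C)(C)C)[C@H](C)[C@H]1O | intermediate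
20 | (2S,3S)-3-[(tert-butyldimethylsilyl)oxy]-2-methylcyclohexan-1-one | C1CC[C@H](O[Si](C)(C)C(C)(C)C)[C@H](C)C1=O | intermediate
21 | kinetic lithium enolate of 20 | C=1CC[C@H](O[Si](C)(C)C(C)(C)C)[C@H](C)C=1O[Li] | intermediate
22 | (5S,6S)-5-[(tert-butyldimethylsilyl)oxy]-6-methylcyclohex-2-en-1-one | C1=CC[C@H](O[Si](C)(C)C(C)(C)C)[C@H](C)C1=O | intermediate
23 | (5S,6S)-5-[(tert-butyldimethylsilyl)oxy]-2-iodo-6-methylcyclohex-2-en-1-one | IC1=CC[C@H](O[Si](C)(C)C(C)(C)C)[C@H](C)C1=O | intermediate
24 | (1S,5S,6R)-5-[(tert-butyldimethylsilyl)oxy]-2-iodo-6-methylcyclohex-2-en-1-ol (OH, CH3, OTBS all cis) | IC1=CC[C@H](O[Si](C)(C)C(C)(C)C)[C@H](C)[C@@H]1O | intermediate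
25 | 2-lithio lithium alkoxide from 24 | [Li]C1=CC[C@H](O[Si](C)(C)C(C)(C)C)[C@H](C)[C@@H]1O[Li] | intermediate
26 | alkenylzinc chloride (lithium alkoxide) from 25 | Cl[Zn]C1=CC[C@H](O[Si](C)(C)C(C)(C)C)[C@H](C)[C@@H]1O[Li] | intermediate
27 | tert-butyl 4-{[(2E)-3-{(4S,5R,6S)-4-[(tert-butyldimethylsilyl)oxy]-6-hydroxy-5-methylcyclohex-1-en-1-yl}-2-chloroprop-2-en-1-yl](methyl)amino}-4-oxobutanoate | CC(C)(C)OC(=O)CCC(=O)N(C)C/C(Cl)=C\C1=CC[C@H](O[Si](C)(C)C(C)(C)C)[C@H](C)[C@@H]1O | intermediate
28 | tert-butyl 4-{[(2E)-3-{(1S,2S,3R,4S,6R)-4-[(tert-butyldimethylsilyl)oxy]-2-hydroxy-3-methyl-7-oxabicyclo[4.1.0]heptan-1-yl}-2-chloroprop-2-en-1-yl](methyl)amino}-4-oxobutanoate | CC(C)(C)OC(=O)CCC(=O)N(C)C/C(Cl)=C\[C@@]12O[C@@H]1C[C@H](O[Si](C)(C)C(C)(C)C)[C@H](C)[C@@H]2O | intermediate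
29 | tert-butyl 4-{[(2E)-3-{(1R,3S,4S,6R)-4-[(tert-butyldimethylsilyl)oxy]-3-methyl-2-oxo-7-oxabicyclo[4.1.0]heptan-1-yl}-2-chloroprop-2-en-1-yl](methyl)amino}-4-oxobutanoate | CC(C)(C)OC(=O)CCC(=O)N(C)C/C(Cl)=C\[C@@]12O[C@@H]1C[C@H](O[Si](C)(C)C(C)(C)C)[C@H](C)C2=O | intermediate
30 | tert-butyl 4-{[(2E)-2-chloro-3-[(1R,3S,4S,6R)-4-hydroxy-3-methyl-2-oxo-7-oxabicyclo[4.1.0]heptan-1-yl]prop-2-en-1-yl](methyl)amino}-4-oxobutanoate | CC(C)(C)OC(=O)CCC(=O)N(C)C/C(Cl)=C\[C@@]12O[C@@H]1C[C@H](O)[C@H](C)C2=O | intermediate
31 | tert-butyl 4-{[(2E)-3-[(1R,3S,4S,6R)-4-acetoxy-3-methyl-2-oxo-7-oxabicyclo[4.1.0]heptan-1-yl]-2-chloroprop-2-en-1-yl](methyl)amino}-4-oxobutanoate | CC(C)(C)OC(=O)CCC(=O)N(C)C/C(Cl)=C\[C@@]12O[C@@H]1C[C@H](OC(C)=O)[C@H](C)C2=O | intermediate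
32 | 4-{[(2E)-3-[(1R,3S,4S,6R)-4-acetoxy-3-methyl-2-oxo-7-oxabicyclo[4.1.0]heptan-1-yl]-2-chloroprop-2-en-1-yl](methyl)amino}-4-oxobutanoic acid | OC(=O)CCC(=O)N(C)C/C(Cl)=C\[C@@]12O[C@@H]1C[C@H](OC(C)=O)[C@H](C)C2=O | intermediate
33 | 1,3-dioxoisoindolin-2-yl ester of 32 | O=C(CCC(=O)N(C)C/C(Cl)=C\[C@@]12O[C@@H]1C[C@H](OC(C)=O)[C@H](C)C2=O)ON1C(=O)c2ccccc2C1=O | intermediate
34 | (4E,7R)-N-{(2E)-3-[(1R,3S,4S,6R)-4-acetoxy-3-methyl-2-oxo-7-oxabicyclo[4.1.0]heptan-1-yl]-2-chloroprop-2-en-1-yl}-7-methoxy-N-methyltetradec-4-enamide | CCCCCCC[C@H](C/C=C/CCC(=O)N(C)C/C(Cl)=C\[C@@]12O[C@@H]1C[C@H](OC(C)=O)[C@H](C)C2=O)OC | target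

## Step count and risks

Total step count: 22. Longest linear sequence: 15 steps (15 to 34, steps 8–22).

**Step 22.**
- What may go wrong: electron transfer from the cathode or from low-valent nickel to the α,β-epoxy ketone could cause reductive C–O opening. Opening of the oxirane could also be assisted by iodide and magnesium ions. The primary radical could be lost to hydrogen abstraction before nickel captures it.
- Fallback (sets out from 8 and 33, comes back at 34): a redox-neutral decarboxylative alkenylation with a preformed organozinc, without current or external reductant.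
- Iodine–lithium exchange on 8 (t-BuLi, −78 °C) and transmetalation with ZnCl2 give [(1E,4R)-4-methoxyundec-1-en-1-yl]zinc chloride F1.
- F1 is coupled with 33 under Ni(acac)2/2,2'-bipyridine catalysis in THF/DMF at rt to form the same C3–C4 bond and deliver 34.

**Step 5.**
- What may go wrong: chloride could open the iodirenium ion at the terminal carbon, because the CH2OH group pulls electron density inductively. Ion-pair collapse could also erode the anti stereochemistry.
- Fallback (sets out from 9, comes back at 10): the halogens are introduced one at a time by syn hydrometalation and two retentive metal–halogen replacements.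
- Double deprotonation (n-BuLi, 2 equiv) and silylation (Me3SiCl, 2 equiv) give trimethyl{3-[(trimethylsilyl)oxy]prop-1-yn-1-yl}silane F2.
- The O-silyl group of F2 is hydrolysed in the acidic work-up to give 3-(trimethylsilyl)prop-2-yn-1-ol F3.
- Syn hydrostannation (Bu3SnH, PdCl2(PPh3)2) should place tin on C2, next to the carbinol carbon and away from silicon, giving (E)-2-(tributylstannyl)-3-(trimethylsilyl)prop-2-en-1-ol F4.
- CuCl2 in THF replaces tin by chlorine with retention to give (E)-2-chloro-3-(trimethylsilyl)prop-2-en-1-ol F5.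
- Iododesilylation with N-iodosuccinimide in hexafluoroisopropanol, again with retention, gives 10.

**Step 14.**
- What may go wrong: poor facial selectivity of hydride delivery to C1' would misdirect the epoxidation of step 16.
- Fallback (sets out from 23, comes back at 24): the carbinol centre is set by SN2 inversion instead of by facial bias.
- The C1' epimer formed in the reduction of 23, (1R,5S,6R)-5-[(tert-butyldimethylsilyl)oxy]-2-iodo-6-methylcyclohex-2-en-1-ol F6, is separated.
- A Mitsunobu reaction on F6 (4-nitrobenzoic acid, PPh3, DIAD) gives (1S,5S,6R)-5-[(tert-butyldimethylsilyl)oxy]-2-iodo-6-methylcyclohex-2-en-1-yl 4-nitrobenzoate F7.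
- Methanolysis of F7 (K2CO3, MeOH) gives 24.

## Further compounds

F1 | step 22 | [(1E,4R)-4-methoxyundec-1-en-1-yl]zinc chloride | CCCCCCC[C@H](C/C=C/[Zn]Cl)OC
F2 | step 5 | trimethyl{3-[(trimethylsilyl)oxy]prop-1-yn-1-yl}silane | C[Si](C)(C)C#CCO[Si](C)(C)C
F3 | step 5 | 3-(trimethylsilyl)prop-2-yn-1-ol | C[Si](C)(C)C#CCO
F4 | step 5 | (E)-2-(tributylstannyl)-3-(trimethylsilyl)prop-2-en-1-ol | OC/C([Sn](CCCC)(CCCC)CCCC)=C\[Si](C)(C)C
F5 | step 5 | (E)-2-chloro-3-(trimethylsilyl)prop-2-en-1-ol | OC/C(Cl)=C\[Si](C)(C)C
F6 | step 14 | (1R,5S,6R)-5-[(tert-butyldimethylsilyl)oxy]-2-iodo-6-methylcyclohex-2-en-1-ol | IC1=CC[C@H](O[Si](C)(C)C(C)(C)C)[C@H](C)[C@H]1O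
F7 | step 14 | (1S,5S,6R)-5-[(tert-butyldimethylsilyl)oxy]-2-iodo-6-methylcyclohex-2-en-1-yl 4-nitrobenzoate | IC1=CC[C@H](O[Si](C)(C)C(C)(C)C)[C@H](C)[C@@H]1OC(=O)c1ccc(cc1)[N+](=O)[O-]
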